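**Plan**

1. Retrosynthesis: remove the three acyl groups; cut the lactone O6–C12 bond (carboxylate displacing a C6 mesylate, C12 masked as a vinyl group); return the 4,5-epoxide to the 4Z-alkene; cut ring bond C2–C3 while re-inserting CO2 between C2 and O–C3 (12-membered allyl β-keto lactone); open its ester C–O (acylketene); then cut C1–C2 (Roskamp), C5–C6 (vinyllithium + lactol) and C7–C8 (lactone aldol).
2. Enabling feature: C1(=O)–C2–C3–C4(–O–)C5 of the ten-membered carbocycle is a masked γ,δ-unsaturated ketone C1(=O)–C2–C3–C4=C5. This is the retron of a decarboxylative (Carroll/Tsuji-type) allylation, so the C2–C3 ring bond can arise by extrusion of CO2 from a macrolide two atoms larger.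
3. Forward: butyrolactone (C6, C7, C11–C13) + C8–C10/C1 aldehyde by aldol; lactol opened by the C3–C5 Z-vinyllithium; chain end homologated to a β-keto ester; 12-membered lactone by acylketene capture; Pd(0) ring contraction to the cyclodecenone; then epoxide, γ-lactone (last ring) and acylations.
4. Stereochemistry: C11 from Rh/(S)-BINAP conjugate addition; C7 and C8 from the lactone E-enolate anti-aldol (anti to the C11 vinyl group); C10 from (S)-2-methylglycidol; C6 from Felkin/1,3-anti addition followed by SN2 inversion; C4/C5 from OH-directed epoxidation of the 4Z-alkene.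

Key step: step 17

Remark: the SMILES is read as drawn, i.e. (4R,5S,6S,7S,8S,10R,11R) with a cis-4,5-epoxide (C3 and C6 on the same side of the oxirane) and a cis-fused 6,12-lactone carrying C5, C8 and C13 on one face. Germacranolide locants are used throughout (C1 ketone, C4/C5 epoxide, C6 lactone carbinol, C8 methacrylate carbinol, C10 acetoxy carbon, C12 lactone carbonyl, C13 acetoxymethyl).

**Route**

Step 1
Reactants: 1 furan-2(5H)-one
Product: 2 (S)-4-vinyldihydrofuran-2(3H)-one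
Conditions: vinylboronic acid pinacol ester (1.5 equiv), [Rh(cod)Cl]2 (2.5 mol %), (S)-BINAP (5.5 mol %), Et3N, dioxane/H2O 10:1, 60 °C
Reagents that add atoms: vinylboronic acid pinacol ester, C=CB1OC(C)(C)C(C)(C)O1
Why: Hayashi–Miyaura Rh(I)/BINAP asymmetric 1,4-addition of an alkenylboron reagent to the butenolide, in which the ligand selects the enantioface and sets C11 ((S)-BINAP is expected to give the S-lactone by analogy with cyclic enones; the antipode would be used otherwise).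

Step 2
Reactants: 3 (S)-(2-methyloxiran-2-yl)methanol
Product: 4 (R)-2-methylpent-4-ene-1,2-diol
Conditions: CH2=CHMgBr (2.5 equiv), CuI (10 mol %), THF, −30 → 0 °C; aq NH4Cl
Reagents that add atoms: vinylmagnesium bromide, C=C[Mg]Br
Why: Copper-catalysed SN2 opening of the 2,2-disubstituted epoxide at its CH2 terminus, which leaves the quaternary carbinol centre (future C10) of the chiral-pool glycidol untouched.

Step 3
Reactants: 4 (R)-2-methylpent-4-ene-1,2-diol
Product: 5 (R)-2-methyl-1,2-bis(triethylsilyloxy)pent-4-ene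
Conditions: TESOTf (2.4 equiv), 2,6-lutidine, CH2Cl2, −78 → 0 °C
Reagents that add atoms: triethylsilyl triflate, CC[Si](CC)(CC)OS(=O)(=O)C(F)(F)F
Why: Silyl triflate/lutidine silylation protects both the primary and the tertiary hydroxyl.

Step 4
Reactants: 5 (R)-2-methyl-1,2-bis(triethylsilyloxy)pent-4-ene
Product: 7 (R)-3-methyl-3,4-bis(triethylsilyloxy)butanal, via ozonide 6 (not isolated)
Conditions: O3, CH2Cl2, −78 °C; then PPh3, −78 °C → rt
Reagents that add atoms: ozone, [O-][O+]=O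
Why: Ozonolysis with reductive work-up converts the terminal alkene into the C8 aldehyde without touching the silyl ethers.

Step 5
Reactants: 8 prop-2-yn-1-ol
Product: 10 (Z)-3-iodo-2-methylprop-2-en-1-ol, via alkenylmagnesium species 9 (not isolated)
Conditions: MeMgBr (2.5 equiv), CuI (10 mol %), THF, −10 °C → rt; then I2, −20 → 0 °C
Reagents that add atoms: methylmagnesium bromide, C[Mg]Br; iodine, II
Why: Copper-catalysed anti-carbomagnesiation of the propargylic alkoxide through a five-membered magnesium chelate, then iodinolysis with retention, places iodine cis to CH2OH (the future 4Z-alkene).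

Step 6
Reactants: 10 (Z)-3-iodo-2-methylprop-2-en-1-ol
Product: 11 (Z)-1-iodo-3-(4-methoxybenzyloxy)-2-methylprop-1-ene
Conditions: NaH, PMBCl, Bu4NI (cat.), THF/DMF, 0 °C → rt
Reagents that add atoms: 4-methoxybenzyl chloride, COc1ccc(CCl)cc1
Why: Williamson etherification protects O3 with a group that can later be removed oxidatively in the presence of silyl ethers.

Step 7
Reactants: 2 (S)-4-vinyldihydrofuran-2(3H)-one; 7 (R)-3-methyl-3,4-bis(triethylsilyloxy)butanal
Product: 13 (3S,4R)-3-[(1S,3R)-1-hydroxy-3-methyl-3,4-bis(triethylsilyloxy)butyl]-4-vinyldihydrofuran-2(3H)-one, via boron enolate 12 (not isolated)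
Conditions: 2, c-Hex2BOTf (1.3 equiv), Et3N (1.6 equiv), CH2Cl2, −78 °C; then 7, −78 → −20 °C; pH 7 buffer, MeOH, 30 % H2O2, 0 °C
Reagents that add atoms: none
Why: Boron-mediated aldol of the ring-locked E(O)-enolate through a Zimmerman–Traxler chair should give the anti (C7/C8) adduct with the aldehyde entering anti to the C11 vinyl group (3,4-trans), so C7 and C8 are both set by the lactone.

Step 8
Reactants: 13 aldol adduct
Product: 14 (3S,4R)-3-[(1S,3R)-1-(tert-butyldimethylsilyloxy)-3-methyl-3,4-bis(triethylsilyloxy)butyl]-4-vinyldihydrofuran-2(3H)-one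
Conditions: TBSOTf, 2,6-lutidine, CH2Cl2, −78 → −20 °C
Reagents that add atoms: tert-butyldimethylsilyl triflate, CC(C)(C)[Si](C)(C)OS(=O)(=O)C(F)(F)F
Why: Low-temperature triflate silylation protects O8 without retro-aldol cleavage.

Step 9
Reactants: 14 silylated lactone
Product: 15 (3S,4R)-3-[(1S,3R)-1-(tert-butyldimethylsilyloxy)-3-methyl-3,4-bis(triethylsilyloxy)butyl]-4-vinyltetrahydrofuran-2-ol (anomer mixture)
Conditions: DIBAL-H (1.1 equiv), CH2Cl2, −78 °C; Rochelle salt
Reagents that add atoms: none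
Why: DIBAL half-reduction of a γ-lactone stops at the lactol at −78 °C and unmasks C6 at the aldehyde level.

Step 10
Reactants: 11 (Z)-1-iodo-3-(4-methoxybenzyloxy)-2-methylprop-1-ene; 15 lactol
Product: 17 (2Z,4S,5R,6S,8R)-6-(tert-butyldimethylsilyloxy)-5-[(2R)-1-hydroxybut-3-en-2-yl]-1-(4-methoxybenzyloxy)-2,8-dimethyl-8,9-bis(triethylsilyloxy)non-2-en-4-ol, via vinyllithium 16 (not isolated)
Conditions: 11 (3.0 equiv), t-BuLi (6.0 equiv), Et2O, −78 °C; then 15, −78 → −30 °C; aq NH4Cl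
Reagents that add atoms: none
Why: Iodine–lithium exchange with retention of the Z geometry and addition to the open aldehyde form of the lactol, where Felkin–Anh control (C8 branch as the large group) and 1,3-anti induction by the β-silyloxy group reinforce each other, should give the 6,7-syn-6,8-anti carbinol (C6 deliberately epimeric to the target).

Step 11
Reactants: 17 diol
Product: 18 (2Z,4S,5R,6S,8R)-5-[(2R)-1-acetoxybut-3-en-2-yl]-6-(tert-butyldimethylsilyloxy)-1-(4-methoxybenzyloxy)-2,8-dimethyl-8,9-bis(triethylsilyloxy)non-2-en-4-ol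
Conditions: AcCl (1.1 equiv), 2,4,6-collidine, CH2Cl2, −78 °C
Reagents that add atoms: acetyl chloride, CC(=O)Cl
Why: Low-temperature acylation with acetyl chloride/collidine is selective for the primary C13 hydroxyl over the hindered secondary allylic C6 hydroxyl and installs the final C13 acetate.

Step 12
Reactants: 18 monoacetate
Product: 19 (2Z,4S,5S,6S,8R)-5-[(2R)-1-acetoxybut-3-en-2-yl]-6-(tert-butyldimethylsilyloxy)-1-(4-methoxybenzyloxy)-2,8-dimethyl-4,8,9-tris(triethylsilyloxy)non-2-ene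
Conditions: TESCl, imidazole, DMF, 0 °C
Reagents that add atoms: chlorotriethylsilane, CC[Si](Cl)(CC)CC
Why: Silylation masks O6 as a non-ionisable, non-nucleophilic ether for the oxidation and palladium steps.

Step 13
Reactants: 19 tris-TES ether
Product: 20 (2R,4S,5S,6S,7Z)-5-[(2R)-1-acetoxybut-3-en-2-yl]-4-(tert-butyldimethylsilyloxy)-9-(4-methoxybenzyloxy)-2,8-dimethyl-2,6-bis(triethylsilyloxy)non-7-enal
Conditions: (COCl)2, DMSO, CH2Cl2, −78 → −35 °C; then Et3N, −78 → 0 °C
Reagents that add atoms: none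
Why: Under Swern conditions a primary triethylsilyl ether is cleaved and oxidised directly to the aldehyde, whereas secondary and tertiary silyl ethers and the PMB ether are left intact.

Step 14
Reactants: 20 aldehyde
Product: 21 tert-butyl (4R,6S,7S,8S,9Z)-7-[(2R)-1-acetoxybut-3-en-2-yl]-6-(tert-butyldimethylsilyloxy)-11-(4-methoxybenzyloxy)-4,10-dimethyl-3-oxo-4,8-bis(triethylsilyloxy)undec-9-enoate
Conditions: tert-butyl diazoacetate (1.5 equiv), SnCl2 (20 mol %), CH2Cl2, rt
Reagents that add atoms: tert-butyl diazoacetate, [N-]=[N+]=CC(=O)OC(C)(C)C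
Why: Roskamp reaction (Lewis-acid-promoted diazoacetate addition, 1,2-hydride shift and loss of N2) converts the non-enolisable α-silyloxy aldehyde into the β-keto ester and forms C1–C2.

Step 15
Reactants: 21 β-keto ester
Product: 22 tert-butyl (4R,6S,7S,8S,9Z)-7-[(2R)-1-acetoxybut-3-en-2-yl]-6-(tert-butyldimethylsilyloxy)-11-hydroxy-4,10-dimethyl-3-oxo-4,8-bis(triethylsilyloxy)undec-9-enoate
Conditions: DDQ (1.3 equiv), CH2Cl2/pH 7 buffer 10:1, 0 °C
Reagents that add atoms: none
Why: Oxidative cleavage of the PMB ether by DDQ frees the primary allylic O3 hydroxyl without affecting silyl ethers, acetate or β-keto ester.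

Step 16
Reactants: 22 seco hydroxy β-keto ester
Product: 24 (5R,7S,8S,9S,10Z)-8-[(2R)-1-acetoxybut-3-en-2-yl]-7-(tert-butyldimethylsilyloxy)-5,11-dimethyl-5,9-bis(triethylsilyloxy)oxacyclododec-10-ene-2,4-dione, via acylketene 23 (not isolated)
Conditions: toluene, 110 °C, slow addition by syringe pump (final 0.5 mM)
Reagents that add atoms: none
Why: Thermal loss of tert-butanol from the tert-butyl β-keto ester gives an acylketene that is captured intramolecularly by the primary allylic alcohol (acylketene macrolactonization), closing the 12-membered β-keto lactone under neutral conditions.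

Step 17
Reactants: 24 12-membered allyl β-keto lactone
Product: 25 (4Z,6S,7S,8S,10R)-7-[(2R)-1-acetoxybut-3-en-2-yl]-8-(tert-butyldimethylsilyloxy)-4,10-dimethyl-6,10-bis(triethylsilyloxy)cyclodec-4-en-1-one
Conditions: Pd(PPh3)4 (10 mol %), THF (2 mM), 40 °C
Reagents that add atoms: none
Why: Proposed new method: Pd(0) ionises the primary allylic C3–O ester bond of 24 to a π-allylpalladium β-keto carboxylate, which loses CO2 to give the C1/C2 enolate (the only one possible, because C10 is quaternary) tethered to the C3–C5 allyl unit, and C2 then attacks the unsubstituted terminus C3, so that the ring shrinks by the two extruded atoms. The closest known reaction type is the Tsuji–Saegusa (Carroll-type) decarboxylative allylation of acyclic allyl β-keto esters, together with Tsuji–Trost closures of medium and large carbocycles; its use as a ring contraction of a macrolide is the untested element. The ten-membered carbocycle closes by C2→C3 attack with the C4=C5 alkene left endocyclic, whereas attack at C5 would give an eight-membered ring and is disfavoured at the hindered secondary terminus next to the C6 silyl ether. No new stereocentre is formed; the 4Z geometry should be carried over because the anti-π-allyl formed from the Z-ester is trapped intramolecularly faster than syn–anti exchange at the hindered C5 terminus and because the Z-alkene is the less strained one in the ten-membered ring. Selectivity is needed against O6 participation, β-hydride elimination and oligomerisation, and it is secured by the non-ionisable TES ether on O6, the absence of any added base and high dilution.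

Step 18
Reactants: 25 cyclodecenone
Product: 26 (4Z,6S,7R,8S,10R)-7-[(2R)-1-acetoxybut-3-en-2-yl]-8-(tert-butyldimethylsilyloxy)-6-hydroxy-4,10-dimethyl-10-(triethylsilyloxy)cyclodec-4-en-1-one
Conditions: PPTS (0.3 equiv), MeOH/CH2Cl2 1:3, 0 °C
Reagents that add atoms: none
Why: Mild acid methanolysis removes the secondary TES ether much faster than the tertiary TES and the secondary TBS ether, freeing only the allylic C6 hydroxyl.

Step 19
Reactants: 26 allylic alcohol
Product: 27 (4R,5S,6R,7R,8S,10R)-7-[(2R)-1-acetoxybut-3-en-2-yl]-8-(tert-butyldimethylsilyloxy)-4,5-epoxy-6-hydroxy-4,10-dimethyl-10-(triethylsilyloxy)cyclodecan-1-one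
Conditions: m-CPBA (1.2 equiv), NaHCO3, CH2Cl2, 0 °C
Reagents that add atoms: 3-chloroperbenzoic acid, O=C(OO)c1cccc(Cl)c1
Why: Hydroxyl-directed (Henbest) peracid epoxidation of the electron-rich trisubstituted alkene, with H6 held in the alkene plane by A(1,3) strain as in medium-ring cis-cycloalk-2-enols, should deliver oxygen syn to O6 on the exo face (threo, ring-trans) and so set C4 and C5, leaving the terminal vinyl group untouched.

Step 20
Reactants: 27 epoxy alcohol
Product: 28 (4R,5S,6R,7S,8S,10R)-7-[(2R)-1-acetoxybut-3-en-2-yl]-8-(tert-butyldimethylsilyloxy)-4,5-epoxy-4,10-dimethyl-6-(methylsulfonyloxy)-10-(triethylsilyloxy)cyclodecan-1-one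
Conditions: MsCl, Et3N, CH2Cl2, −20 °C
Reagents that add atoms: methanesulfonyl chloride, CS(=O)(=O)Cl
Why: Mesylation of the only free hydroxyl turns O6 into a leaving group for the inverting lactonisation.

Step 21
Reactants: 28 mesylate
Product: 30 (4R,5S,6S,7R,8S,10R,11R)-13-acetoxy-8-(tert-butyldimethylsilyloxy)-4,5-epoxy-1-oxo-10-(triethylsilyloxy)germacran-6,12-olide, via carboxylic acid 29 (not isolated)
Conditions: RuCl3·xH2O (5 mol %), NaIO4 (4.2 equiv), MeCN/CCl4/H2O, 0 °C → rt; then NaHCO3, DMF, 40 °C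
Reagents that add atoms: sodium periodate, [Na+].[O-]I(=O)(=O)=O; water, O
Why: RuO4 cleavage of the now unique C=C bond turns the C11 vinyl group into the C12 carboxylic acid, whose carboxylate displaces the C6 mesylate by intramolecular SN2 (5-exo-tet) with inversion, closing the cis-fused γ-lactone and setting C6 (6R → 6S).

Step 22
Reactants: 30 bis-silylated lactone
Product: 31 (4R,5S,6S,7S,8S,10R,11R)-13-acetoxy-4,5-epoxy-8,10-dihydroxy-1-oxogermacran-6,12-olide
Conditions: HF·pyridine, pyridine, THF, 0 °C → rt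
Reagents that add atoms: none
Why: Pyridine-buffered HF·pyridine removes the secondary TBS and tertiary TES ethers under conditions that spare the epoxide, the acetate and the base-sensitive β-acetoxy lactone.

Step 23
Reactants: 31 diol
Product: 32 (4R,5S,6S,7S,8S,10R,11R)-13-acetoxy-4,5-epoxy-10-hydroxy-8-methacryloyloxy-1-oxogermacran-6,12-olide
Conditions: methacrylic anhydride (1.5 equiv), DMAP (0.2 equiv), pyridine, CH2Cl2, 0 °C → rt
Reagents that add atoms: methacrylic anhydride, C=C(C)C(=O)OC(=O)C(C)=C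
Why: DMAP-catalysed acylation takes place at the secondary C8 hydroxyl, while the tertiary α-keto C10 hydroxyl does not react under these mild conditions.

Step 24
Reactants: 32 tertiary alcohol
Product: 33 (4R,5S,6S,7S,8S,10R,11R)-10,13-diacetoxy-4,5-epoxy-8-methacryloyloxy-1-oxogermacran-6,12-olide (CNP0166747.1)
Conditions: Ac2O, DMAP, pyridine, 40 °C
Reagents that add atoms: acetic anhydride, CC(=O)OC(C)=O
Why: Forcing DMAP-catalysed acetylation esterifies the remaining tertiary hydroxyl without a base strong enough to eliminate the 13-acetoxy group.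

**Compound list**

1 | furan-2(5H)-one | O=C1C=CCO1 | starting material
2 | (S)-4-vinyldihydrofuran-2(3H)-one | O=C1C[C@@H](C=C)CO1 | intermediate
3 | (S)-(2-methyloxiran-2-yl)methanol | OC[C@@]1(C)CO1 | starting material
4 | (R)-2-methylpent-4-ene-1,2-diol | C=CC[C@@](C)(O)CO | intermediate
5 | (R)-2-methyl-1,2-bis(triethylsilyloxy)pent-4-ene | C=CC[C@@](C)(O[Si](CC)(CC)CC)CO[Si](CC)(CC)CC | intermediate
6 | ozonide (1,2,4-trioxolane) of 5 | C1OC(C[C@@](C)(O[Si](CC)(CC)CC)CO[Si](CC)(CC)CC)OO1 | intermediate (not isolated)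
7 | (R)-3-methyl-3,4-bis(triethylsilyloxy)butanal | O=CC[C@@](C)(O[Si](CC)(CC)CC)CO[Si](CC)(CC)CC | intermediate
8 | prop-2-yn-1-ol | C#CCO | starting material
9 | (Z)-3-(bromomagnesio)-2-methylprop-2-en-1-olate magnesium bromide | C/C(CO[Mg]Br)=C/[Mg]Br | intermediate (not isolated)
10 | (Z)-3-iodo-2-methylprop-2-en-1-ol | C/C(CO)=C/I | intermediate
11 | (Z)-1-iodo-3-(4-methoxybenzyloxy)-2-methylprop-1-ene | C/C(COCc1ccc(OC)cc1)=C/I | intermediate
12 | dicyclohexylboron enolate of 2 | C=C[C@H]1COC(OB(C2CCCCC2)C2CCCCC2)=C1 | intermediate (not isolated)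
13 | (3S,4R)-3-[(1S,3R)-1-hydroxy-3-methyl-3,4-bis(triethylsilyloxy)butyl]-4-vinyldihydrofuran-2(3H)-one | O=C1OC[C@H](C=C)[C@H]1[C@@H](O)C[C@@](C)(O[Si](CC)(CC)CC)CO[Si](CC)(CC)CC | intermediate
14 | (3S,4R)-3-[(1S,3R)-1-(tert-butyldimethylsilyloxy)-3-methyl-3,4-bis(triethylsilyloxy)butyl]-4-vinyldihydrofuran-2(3H)-one | O=C1OC[C@H](C=C)[C@H]1[C@@H](O[Si](C)(C)C(C)(C)C)C[C@@](C)(O[Si](CC)(CC)CC)CO[Si](CC)(CC)CC | intermediate
15 | (3S,4R)-3-[(1S,3R)-1-(tert-butyldimethylsilyloxy)-3-methyl-3,4-bis(triethylsilyloxy)butyl]-4-vinyltetrahydrofuran-2-ol (anomer mixture) | OC1OC[C@H](C=C)[C@H]1[C@@H](O[Si](C)(C)C(C)(C)C)C[C@@](C)(O[Si](CC)(CC)CC)CO[Si](CC)(CC)CC | intermediate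
16 | (Z)-[3-(4-methoxybenzyloxy)-2-methylprop-1-enyl]lithium | C/C(COCc1ccc(OC)cc1)=C/[Li] | intermediate (not isolated)
17 | (2Z,4S,5R,6S,8R)-6-(tert-butyldimethylsilyloxy)-5-[(2R)-1-hydroxybut-3-en-2-yl]-1-(4-methoxybenzyloxy)-2,8-dimethyl-8,9-bis(triethylsilyloxy)non-2-en-4-ol | COc1ccc(COC/C(C)=C\[C@H](O)[C@@H]([C@@H](C=C)CO)[C@@H](O[Si](C)(C)C(C)(C)C)C[C@@](C)(O[Si](CC)(CC)CC)CO[Si](CC)(CC)CC)cc1 | intermediate
18 | (2Z,4S,5R,6S,8R)-5-[(2R)-1-acetoxybut-3-en-2-yl]-6-(tert-butyldimethylsilyloxy)-1-(4-methoxybenzyloxy)-2,8-dimethyl-8,9-bis(triethylsilyloxy)non-2-en-4-ol | COc1ccc(COC/C(C)=C\[C@H](O)[C@@H]([C@@H](C=C)COC(C)=O)[C@@H](O[Si](C)(C)C(C)(C)C)C[C@@](C)(O[Si](CC)(CC)CC)CO[Si](CC)(CC)CC)cc1 | intermediate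
19 | (2Z,4S,5S,6S,8R)-5-[(2R)-1-acetoxybut-3-en-2-yl]-6-(tert-butyldimethylsilyloxy)-1-(4-methoxybenzyloxy)-2,8-dimethyl-4,8,9-tris(triethylsilyloxy)non-2-ene | COc1ccc(COC/C(C)=C\[C@H](O[Si](CC)(CC)CC)[C@@H]([C@@H](C=C)COC(C)=O)[C@@H](O[Si](C)(C)C(C)(C)C)C[C@@](C)(O[Si](CC)(CC)CC)CO[Si](CC)(CC)CC)cc1 | intermediate
20 | (2R,4S,5S,6S,7Z)-5-[(2R)-1-acetoxybut-3-en-2-yl]-4-(tert-butyldimethylsilyloxy)-9-(4-methoxybenzyloxy)-2,8-dimethyl-2,6-bis(triethylsilyloxy)non-7-enal | COc1ccc(COC/C(C)=C\[C@H](O[Si](CC)(CC)CC)[C@@H]([C@@H](C=C)COC(C)=O)[C@@H](O[Si](C)(C)C(C)(C)C)C[C@@](C)(O[Si](CC)(CC)CC)C=O)cc1 | intermediate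
21 | tert-butyl (4R,6S,7S,8S,9Z)-7-[(2R)-1-acetoxybut-3-en-2-yl]-6-(tert-butyldimethylsilyloxy)-11-(4-methoxybenzyloxy)-4,10-dimethyl-3-oxo-4,8-bis(triethylsilyloxy)undec-9-enoate | COc1ccc(COC/C(C)=C\[C@H](O[Si](CC)(CC)CC)[C@@H]([C@@H](C=C)COC(C)=O)[C@@H](O[Si](C)(C)C(C)(C)C)C[C@@](C)(O[Si](CC)(CC)CC)C(=O)CC(=O)OC(C)(C)C)cc1 | intermediate
22 | tert-butyl (4R,6S,7S,8S,9Z)-7-[(2R)-1-acetoxybut-3-en-2-yl]-6-(tert-butyldimethylsilyloxy)-11-hydroxy-4,10-dimethyl-3-oxo-4,8-bis(triethylsilyloxy)undec-9-enoate | OC/C(C)=C\[C@H](O[Si](CC)(CC)CC)[C@@H]([C@@H](C=C)COC(C)=O)[C@@H](O[Si](C)(C)C(C)(C)C)C[C@@](C)(O[Si](CC)(CC)CC)C(=O)CC(=O)OC(C)(C)C | intermediate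
23 | acylketene from 22 (C1 ketone with C2=C=O) | OC/C(C)=C\[C@H](O[Si](CC)(CC)CC)[C@@H]([C@@H](C=C)COC(C)=O)[C@@H](O[Si](C)(C)C(C)(C)C)C[C@@](C)(O[Si](CC)(CC)CC)C(=O)C=C=O | intermediate (not isolated)
24 | (5R,7S,8S,9S,10Z)-8-[(2R)-1-acetoxybut-3-en-2-yl]-7-(tert-butyldimethylsilyloxy)-5,11-dimethyl-5,9-bis(triethylsilyloxy)oxacyclododec-10-ene-2,4-dione | O=C1CC(=O)[C@](C)(O[Si](CC)(CC)CC)C[C@H](O[Si](C)(C)C(C)(C)C)[C@H]([C@@H](C=C)COC(C)=O)[C@@H](O[Si](CC)(CC)CC)/C=C(C)\CO1 | intermediate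
25 | (4Z,6S,7S,8S,10R)-7-[(2R)-1-acetoxybut-3-en-2-yl]-8-(tert-butyldimethylsilyloxy)-4,10-dimethyl-6,10-bis(triethylsilyloxy)cyclodec-4-en-1-one | O=C1CC/C(C)=C\[C@H](O[Si](CC)(CC)CC)[C@@H]([C@@H](C=C)COC(C)=O)[C@@H](O[Si](C)(C)C(C)(C)C)C[C@@]1(C)O[Si](CC)(CC)CC | intermediate
26 | (4Z,6S,7R,8S,10R)-7-[(2R)-1-acetoxybut-3-en-2-yl]-8-(tert-butyldimethylsilyloxy)-6-hydroxy-4,10-dimethyl-10-(triethylsilyloxy)cyclodec-4-en-1-one | O=C1CC/C(C)=C\[C@H](O)[C@@H]([C@@H](C=C)COC(C)=O)[C@@H](O[Si](C)(C)C(C)(C)C)C[C@@]1(C)O[Si](CC)(CC)CC | intermediate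
27 | (4R,5S,6R,7R,8S,10R)-7-[(2R)-1-acetoxybut-3-en-2-yl]-8-(tert-butyldimethylsilyloxy)-4,5-epoxy-6-hydroxy-4,10-dimethyl-10-(triethylsilyloxy)cyclodecan-1-one | O=C1CC[C@@]2(C)O[C@H]2[C@H](O)[C@@H]([C@@H](C=C)COC(C)=O)[C@@H](O[Si](C)(C)C(C)(C)C)C[C@@]1(C)O[Si](CC)(CC)CC | intermediate
28 | (4R,5S,6R,7S,8S,10R)-7-[(2R)-1-acetoxybut-3-en-2-yl]-8-(tert-butyldimethylsilyloxy)-4,5-epoxy-4,10-dimethyl-6-(methylsulfonyloxy)-10-(triethylsilyloxy)cyclodecan-1-one | O=C1CC[C@@]2(C)O[C@H]2[C@H](OS(C)(=O)=O)[C@@H]([C@@H](C=C)COC(C)=O)[C@@H](O[Si](C)(C)C(C)(C)C)C[C@@]1(C)O[Si](CC)(CC)CC | intermediate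
29 | (11R)-C12 carboxylic acid of 28 (vinyl group replaced by CO2H) | O=C1CC[C@@]2(C)O[C@H]2[C@H](OS(C)(=O)=O)[C@@H]([C@@H](C(=O)O)COC(C)=O)[C@@H](O[Si](C)(C)C(C)(C)C)C[C@@]1(C)O[Si](CC)(CC)CC | intermediate (not isolated)
30 | (4R,5S,6S,7R,8S,10R,11R)-13-acetoxy-8-(tert-butyldimethylsilyloxy)-4,5-epoxy-1-oxo-10-(triethylsilyloxy)germacran-6,12-olide | CC(C)(C)[Si](C)(C)O[C@H]1C[C@@](C)(O[Si](CC)(CC)CC)C(=O)CC[C@@]2(C)O[C@H]2[C@H]2OC(=O)[C@@H](COC(C)=O)[C@H]21 | intermediate
31 | (4R,5S,6S,7S,8S,10R,11R)-13-acetoxy-4,5-epoxy-8,10-dihydroxy-1-oxogermacran-6,12-olide | O[C@H]1C[C@@](C)(O)C(=O)CC[C@@]2(C)O[C@H]2[C@H]2OC(=O)[C@@H](COC(C)=O)[C@H]21 | intermediate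
32 | (4R,5S,6S,7S,8S,10R,11R)-13-acetoxy-4,5-epoxy-10-hydroxy-8-methacryloyloxy-1-oxogermacran-6,12-olide | C=C(C)C(=O)O[C@H]1C[C@@](C)(O)C(=O)CC[C@@]2(C)O[C@H]2[C@H]2OC(=O)[C@@H](COC(C)=O)[C@H]21 | intermediate
33 | (4R,5S,6S,7S,8S,10R,11R)-10,13-diacetoxy-4,5-epoxy-8-methacryloyloxy-1-oxogermacran-6,12-olide (CNP0166747.1) | C=C(C)C(=O)O[C@H]1C[C@@](C)(OC(C)=O)C(=O)CC[C@@]2(C)O[C@H]2[C@H]2OC(=O)[C@@H](COC(C)=O)[C@H]21 | target

**Count and risks**

Total step count: 24. Longest linear sequence: 21 steps (steps 2–4, then 7–24).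

Steps most likely to fail:

1. Step 17 (Proposed new method). The tethered π-allylpalladium/enolate pair may collapse by β-hydride elimination to a diene, close at the internal allyl terminus, or oligomerise; syn–anti isomerisation of the allyl unit may also erode the Z geometry. The fallback uses known chemistry, sets out from 22 and comes back at 25. Alcohol 22 is converted with methyl chloroformate/pyridine into the allylic methyl carbonate, tert-butyl (4R,6S,7S,8S,9Z)-7-[(2R)-1-acetoxybut-3-en-2-yl]-6-(tert-butyldimethylsilyloxy)-11-(methoxycarbonyloxy)-4,10-dimethyl-3-oxo-4,8-bis(triethylsilyloxy)undec-9-enoate F1. A conventional intramolecular Tsuji–Trost C-allylation of the intact β-keto ester (Pd2(dba)3, dppe, THF, 60 °C, high dilution; the carbonate supplies the base) should then close the ten-membered ring directly to the tert-butyl 2-carboxylate of 25 (C2 epimers) F2. Heating F2 in wet DMSO at 120 °C removes the tert-butoxycarbonyl group (loss of tert-butanol and CO2) and gives 25.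

2. Step 21. The carboxylate may fail to displace the hindered epoxy-carbinyl mesylate (elimination or epoxide opening instead), and the acetoxy-aldehyde stage of the alkene cleavage may epimerise at C11. The fallback sets out from 27 and comes back at 30, moving the inversion to an intermolecular Mitsunobu reaction. Treatment of 27 with chloroacetic acid, PPh3 and DIAD should give the inverted (4R,5S,6S,7R,8S,10R)-6-chloroacetate of 27, F3. Thiourea/NaHCO3 in EtOH removes the chloroacetyl group in the presence of the acetate and gives the C6-inverted (4R,5S,6S,7R,8S,10R)-alcohol F4. RuCl3/NaIO4 cleavage of the vinyl group then gives the (6S,11R)-γ-hydroxy acid F5, which lactonises with retention (cat. PPTS, CH2Cl2) to 30.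

3. Step 10. Facial selectivity in the addition to the lactol-derived aldehyde may be poor, because chelation by the C13 alkoxide can compete with Felkin–Anh/1,3-anti control. The fallback sets out from 18 (carried as the C6-epimer mixture after step 11) and comes back at 18, replacing substrate control by reagent control. Buffered Dess–Martin oxidation gives the (Z)-enone, (2Z,5S,6S,8R)-5-[(2R)-1-acetoxybut-3-en-2-yl]-6-(tert-butyldimethylsilyloxy)-1-(4-methoxybenzyloxy)-2,8-dimethyl-8,9-bis(triethylsilyloxy)non-2-en-4-one F6. Corey–Bakshi–Shibata reduction (Me-CBS enantiomer matched to delivery of hydride to the face giving the 4S carbinol, catecholborane, −78 °C) should then return 18 as a single epimer.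

Further compounds
F1 | step 17 | tert-butyl (4R,6S,7S,8S,9Z)-7-[(2R)-1-acetoxybut-3-en-2-yl]-6-(tert-butyldimethylsilyloxy)-11-(methoxycarbonyloxy)-4,10-dimethyl-3-oxo-4,8-bis(triethylsilyloxy)undec-9-enoate | COC(=O)OC/C(C)=C\[C@H](O[Si](CC)(CC)CC)[C@@H]([C@@H](C=C)COC(C)=O)[C@@H](O[Si](C)(C)C(C)(C)C)C[C@@](C)(O[Si](CC)(CC)CC)C(=O)CC(=O)OC(C)(C)C
F2 | step 17 | tert-butyl 2-carboxylate of 25 (germacrane locants; C2 epimers) | O=C1C(C(=O)OC(C)(C)C)C/C(C)=C\[C@H](O[Si](CC)(CC)CC)[C@@H]([C@@H](C=C)COC(C)=O)[C@@H](O[Si](C)(C)C(C)(C)C)C[C@@]1(C)O[Si](CC)(CC)CC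
F3 | step 21 | (4R,5S,6S,7R,8S,10R)-7-[(2R)-1-acetoxybut-3-en-2-yl]-8-(tert-butyldimethylsilyloxy)-6-(chloroacetoxy)-4,5-epoxy-4,10-dimethyl-10-(triethylsilyloxy)cyclodecan-1-one | O=C1CC[C@@]2(C)O[C@H]2[C@@H](OC(=O)CCl)[C@@H]([C@@H](C=C)COC(C)=O)[C@@H](O[Si](C)(C)C(C)(C)C)C[C@@]1(C)O[Si](CC)(CC)CC
F4 | step 21 | (4R,5S,6S,7R,8S,10R)-7-[(2R)-1-acetoxybut-3-en-2-yl]-8-(tert-butyldimethylsilyloxy)-4,5-epoxy-6-hydroxy-4,10-dimethyl-10-(triethylsilyloxy)cyclodecan-1-one | O=C1CC[C@@]2(C)O[C@H]2[C@@H](O)[C@@H]([C@@H](C=C)COC(C)=O)[C@@H](O[Si](C)(C)C(C)(C)C)C[C@@]1(C)O[Si](CC)(CC)CC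
F5 | step 21 | (6S,11R)-γ-hydroxy acid (F4 with the vinyl group replaced by CO2H) | O=C1CC[C@@]2(C)O[C@H]2[C@@H](O)[C@@H]([C@@H](C(=O)O)COC(C)=O)[C@@H](O[Si](C)(C)C(C)(C)C)C[C@@]1(C)O[Si](CC)(CC)CC
F6 | step 10 | (2Z,5S,6S,8R)-5-[(2R)-1-acetoxybut-3-en-2-yl]-6-(tert-butyldimethylsilyloxy)-1-(4-methoxybenzyloxy)-2,8-dimethyl-8,9-bis(triethylsilyloxy)non-2-en-4-one | COc1ccc(COC/C(C)=C\C(=O)[C@@H]([C@@H](C=C)COC(C)=O)[C@@H](O[Si](C)(C)C(C)(C)C)C[C@@](C)(O[Si](CC)(CC)CC)CO[Si](CC)(CC)CC)cc1
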